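## Retrosynthetic overview

- **Feature.** The route rests on ring B, the central benzene. Going round it, the pattern C–OMe, C–H, C–OH, C–CH2(ring C), C–CH2CH2(ring A), C–H matches a 3-methoxycyclohex-2-en-1-one (C3–OMe, C2–H, C1=O, C6, C5, C4) that lacks one ring double bond.
- **Late disconnections.** The two O-benzyl groups come off last. Arene B goes back to the 5,6-disubstituted enone by dehydrogenation. The C6–CH2(ring C) bond goes back to the alpha-prime enolate of the vinylogous ester and 4-(benzyloxy)benzyl bromide. The enol ether goes back to the mirror-symmetric 5-substituted cyclohexane-1,3-dione.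
- **Early disconnections.** The dione opens to an (E)-hex-3-en-2-one and dimethyl malonate (Michael/Claisen). The enone opens to a 3-arylpropanal and an acetonyl ylide (Wittig). The aldehyde opens to 3-iodophenol and allyl alcohol (Heck).
- **Ring order.** Rings A and C are bought. Ring B is the only ring built: it is closed as the dione, benzylated at C6, and aromatized afterwards.

Key step: step 8

Assumption: the target has no stereocentre, so C5 and C6 of ring B are carried racemic and unseparated; the SMILES of 17 shows one enantiomer of the expected major trans isomer.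

Numbering of ring B (enone numbering, used throughout): C1 carbonyl, C2=C3 enol ether (OMe on C3), C4 methylene, C5 chain-bearing carbon, C6 alpha-prime carbon.

## Route

Step 1
Reactants: 1 3-iodophenol
Product: 2 1-(benzyloxy)-3-iodobenzene
Conditions: BnBr, K2CO3, acetone, reflux
Reagents that add atoms: benzyl bromide BrCc1ccccc1
Why: Williamson ether synthesis: K2CO3 forms the phenoxide, which displaces bromide from benzyl bromide by SN2, and the aryl iodide does not react under these conditions.

Step 2
Reactants: 2 1-(benzyloxy)-3-iodobenzene; 3 allyl alcohol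
Product: 5 3-[3-(benzyloxy)phenyl]propanal, via enol 4 (not isolated)
Conditions: Pd(OAc)2 (cat.), Bu4NCl, NaHCO3, DMF, 40-50 °C
Reagents that add atoms: none
Why: Jeffery-type Heck arylation: the arylpalladium iodide formed by oxidative addition to zerovalent palladium adds across the alkene with the aryl group on the terminal carbon, beta-hydride elimination toward the carbinol carbon gives enol 4, and tautomerization gives the saturated aldehyde without a separate redox step.

Step 3
Reactants: 5 3-[3-(benzyloxy)phenyl]propanal; 6 1-(triphenylphosphoranylidene)propan-2-one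
Product: 7 (E)-6-[3-(benzyloxy)phenyl]hex-3-en-2-one
Conditions: THF, reflux
Reagents that add atoms: none
Why: Wittig olefination with a ketone-stabilized ylide, which is mild enough not to enolize the aldehyde and is reliably E-selective with unbranched aliphatic aldehydes.

Step 4
Reactants: 7 (E)-6-[3-(benzyloxy)phenyl]hex-3-en-2-one; 8 dimethyl malonate
Product: 10 methyl 2-[2-(3-(benzyloxy)phenyl)ethyl]-4,6-dioxocyclohexane-1-carboxylate (racemic; largely enolized), via Michael adduct 9 (not isolated)
Conditions: NaOMe, MeOH, reflux; then cold aq HCl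
Reagents that add atoms: none
Why: Michael addition of sodium dimethyl malonate to the beta-carbon of 7 gives 9, the methyl-ketone enolate of 9 then attacks one ester carbonyl (intramolecular Claisen condensation, 6-exo-trig, closing ring B), and deprotonation of the acidic product pulls the equilibria forward, as in the classical synthesis of 5-substituted cyclohexane-1,3-diones; the two ring stereocentres are epimerizable and one is deleted in step 5.

Step 5
Reactants: 10 methyl 2-[2-(3-(benzyloxy)phenyl)ethyl]-4,6-dioxocyclohexane-1-carboxylate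
Product: 12 5-[2-(3-(benzyloxy)phenyl)ethyl]cyclohexane-1,3-dione, via keto acid 11 (not isolated)
Conditions: 2 M aq NaOH, reflux; then aq HCl to pH 1-2, 90 °C
Reagents that add atoms: none
Why: Ester saponification followed by thermal decarboxylation of beta-keto acid 11 on acidification, the standard end of the malonate route to 1,3-diones, under which an aryl benzyl ether is stable.

Step 6
Reactants: 12 5-[2-(3-(benzyloxy)phenyl)ethyl]cyclohexane-1,3-dione
Product: 13 racemic 3-methoxy-5-[2-(3-(benzyloxy)phenyl)ethyl]cyclohex-2-en-1-one
Conditions: HC(OMe)3, MeOH, TsOH·H2O (cat.), rt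
Reagents that add atoms: methanol CO; trimethyl orthoformate COC(OC)OC
Why: Acid-catalysed vinylogous esterification of the enolized 1,3-dione, driven by the orthoformate as water scavenger; the two carbonyl groups of 12 are related by a mirror plane through C2 and C5, so only one constitution (as a racemate) can form.

Step 7
Reactants: 14 4-(benzyloxy)benzyl alcohol
Product: 15 4-(benzyloxy)benzyl bromide (used freshly prepared)
Conditions: PBr3, Et2O, 0 °C
Reagents that add atoms: phosphorus tribromide BrP(Br)Br
Why: Bromination of a benzylic alcohol by PBr3 through a phosphite ester that bromide displaces (SN2), run cold and worked up quickly because the electron-rich benzylic bromide is prone to self-alkylation.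

Step 8
Reactants: 13 racemic 3-methoxy-5-[2-(3-(benzyloxy)phenyl)ethyl]cyclohex-2-en-1-one; 15 4-(benzyloxy)benzyl bromide
Product: 17 racemic 6-[4-(benzyloxy)benzyl]-3-methoxy-5-[2-(3-(benzyloxy)phenyl)ethyl]cyclohex-2-en-1-one (mainly trans expected; mixture carried on), via lithium enolate 16 (not isolated)
Conditions: LiN(iPr)2 (1.05 equiv), THF, -78 °C; then DMPU, 15 (1.0 equiv), -78 to -20 °C
Reagents that add atoms: none
Why: Lithium diisopropylamide removes a C6 proton, the only sp3 C–H alpha to the ketone, faster than the vinylogous C4 protons, and C6 of the resulting cross-conjugated enolate 16 displaces bromide from 15 in an SN2 reaction. The closest known reaction type is the Stork-Danheiser kinetic alpha-prime alkylation of 3-alkoxycyclohex-2-enones. No ring closes here; the step forms the C6–CH2(ring C) bond on ring B next to the chain-bearing C5. The new C6 stereocentre is set by approach of the bromide to the enolate face opposite the C5 chain (trans), but C6 and C5 both become sp2 in steps 9 and 10, so the diastereomer composition has no consequence. The step needs C6 over C4, C2 and O, and mono- over dialkylation (a 6,6-dibenzyl ketone could never aromatize): low temperature and a slight excess of amide base prevent equilibration to the extended dienolate and proton exchange with the product, the soft benzylic bromide favours carbon over oxygen, and a single equivalent of 15 together with the crowding at substituted C6 disfavours a second alkylation. Because ketone and enol ether oxygens are already different in 13, this bond places the benzyl group ortho to the future OH and para to the future OMe, a choice that electrophilic benzylation of a resorcinol ether would not control.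

Step 9
Reactants: 17 racemic 6-[4-(benzyloxy)benzyl]-3-methoxy-5-[2-(3-(benzyloxy)phenyl)ethyl]cyclohex-2-en-1-one
Product: 19 racemic {[2-(4-(benzyloxy)benzyl)-3-(2-(3-(benzyloxy)phenyl)ethyl)-5-methoxycyclohexa-1,5-dien-1-yl]oxy}trimethylsilane (used crude), via lithium enolate 18 (not isolated)
Conditions: LiN(iPr)2 (1.2 equiv), THF, -78 °C; Me3SiCl, -78 to 0 °C; pentane, cold aq NaHCO3 wash
Reagents that add atoms: chlorotrimethylsilane C[Si](C)(C)Cl
Why: Kinetic alpha-prime deprotonation of the remaining C6–H, as in the second stage of a Stork-Danheiser double alkylation, followed by O-silylation with the hard electrophile Me3SiCl gives the 2-silyloxy diene and removes the C6 stereocentre.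

Step 10
Reactants: 19 racemic silyl dienol ether
Product: 21 2-[4-(benzyloxy)benzyl]-3-[2-(3-(benzyloxy)phenyl)ethyl]-5-methoxyphenol, via cyclohexadienone 20 (not isolated)
Conditions: Pd(OAc)2 (1.1 equiv), MeCN, rt
Reagents that add atoms: none
Why: Saegusa-Ito oxidation: divalent palladium replaces silicon to give the C6 palladium enolate, syn beta-hydride elimination of C5–H gives cross-conjugated dienone 20, and loss of a C4 proton with protonation on oxygen (keto-enol tautomerization driven by aromaticity) gives the phenol.

Step 11
Reactants: 21 2-[4-(benzyloxy)benzyl]-3-[2-(3-(benzyloxy)phenyl)ethyl]-5-methoxyphenol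
Product: 22 IN1159, 2-(4-hydroxybenzyl)-3-[2-(3-hydroxyphenyl)ethyl]-5-methoxyphenol
Conditions: H2 (1 atm), 10% Pd/C, EtOAc/MeOH, rt
Reagents that add atoms: none
Why: Catalytic hydrogenolysis cleaves both O–CH2Ph bonds, whereas the aryl methyl ether, the diarylmethane C–C bonds and the arenes are not attacked at ambient pressure and temperature.

## Compound list

1 | 3-iodophenol | Oc1cccc(I)c1 | starting material
2 | 1-(benzyloxy)-3-iodobenzene | Ic1cccc(OCc2ccccc2)c1 | intermediate
3 | allyl alcohol | C=CCO | starting material
4 | (E)-3-[3-(benzyloxy)phenyl]prop-1-en-1-ol (enol; geometry without consequence) | O/C=C/Cc1cccc(OCc2ccccc2)c1 | intermediate (not isolated)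
5 | 3-[3-(benzyloxy)phenyl]propanal | O=CCCc1cccc(OCc2ccccc2)c1 | intermediate
6 | 1-(triphenylphosphoranylidene)propan-2-one | CC(=O)C=P(c1ccccc1)(c1ccccc1)c1ccccc1 | starting material
7 | (E)-6-[3-(benzyloxy)phenyl]hex-3-en-2-one | CC(=O)/C=C/CCc1cccc(OCc2ccccc2)c1 | intermediate
8 | dimethyl malonate | COC(=O)CC(=O)OC | starting material
9 | racemic dimethyl 2-{1-[3-(benzyloxy)phenyl]-5-oxohexan-3-yl}malonate | COC(=O)C(C(=O)OC)C(CCc1cccc(OCc2ccccc2)c1)CC(C)=O | intermediate (not isolated)
10 | methyl 2-[2-(3-(benzyloxy)phenyl)ethyl]-4,6-dioxocyclohexane-1-carboxylate (racemic, epimerizable, diketo form drawn) | COC(=O)C1C(CCc2cccc(OCc3ccccc3)c2)CC(=O)CC1=O | intermediate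
11 | 2-[2-(3-(benzyloxy)phenyl)ethyl]-4,6-dioxocyclohexane-1-carboxylic acid (racemic) | OC(=O)C1C(CCc2cccc(OCc3ccccc3)c2)CC(=O)CC1=O | intermediate (not isolated)
12 | 5-[2-(3-(benzyloxy)phenyl)ethyl]cyclohexane-1,3-dione | O=C1CC(=O)CC(CCc2cccc(OCc3ccccc3)c2)C1 | intermediate
13 | racemic 3-methoxy-5-[2-(3-(benzyloxy)phenyl)ethyl]cyclohex-2-en-1-one | COC1=CC(=O)CC(CCc2cccc(OCc3ccccc3)c2)C1 | intermediate
14 | 4-(benzyloxy)benzyl alcohol | OCc1ccc(OCc2ccccc2)cc1 | starting material
15 | 4-(benzyloxy)benzyl bromide | BrCc1ccc(OCc2ccccc2)cc1 | intermediate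
16 | lithium enolate of 13 (C1–O, C1=C6; racemic) | [Li+].COC1=CC([O-])=CC(CCc2cccc(OCc3ccccc3)c2)C1 | intermediate (not isolated)
17 | racemic trans-6-[4-(benzyloxy)benzyl]-3-methoxy-5-[2-(3-(benzyloxy)phenyl)ethyl]cyclohex-2-en-1-one (minor cis isomer carried along) | COC1=CC(=O)[C@@H](Cc2ccc(OCc3ccccc3)cc2)[C@H](CCc2cccc(OCc3ccccc3)c2)C1 | intermediate
18 | lithium enolate of 17 (C1–O, C1=C6; racemic) | [Li+].COC1=CC([O-])=C(Cc2ccc(OCc3ccccc3)cc2)C(CCc2cccc(OCc3ccccc3)c2)C1 | intermediate (not isolated)
19 | racemic {[2-(4-(benzyloxy)benzyl)-3-(2-(3-(benzyloxy)phenyl)ethyl)-5-methoxycyclohexa-1,5-dien-1-yl]oxy}trimethylsilane | COC1=CC(O[Si](C)(C)C)=C(Cc2ccc(OCc3ccccc3)cc2)C(CCc2cccc(OCc3ccccc3)c2)C1 | intermediate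
20 | 2-[4-(benzyloxy)benzyl]-3-[2-(3-(benzyloxy)phenyl)ethyl]-5-methoxycyclohexa-2,5-dien-1-one | COC1=CC(=O)C(Cc2ccc(OCc3ccccc3)cc2)=C(CCc2cccc(OCc3ccccc3)c2)C1 | intermediate (not isolated)
21 | 2-[4-(benzyloxy)benzyl]-3-[2-(3-(benzyloxy)phenyl)ethyl]-5-methoxyphenol | COc1cc(O)c(Cc2ccc(OCc3ccccc3)cc2)c(CCc2cccc(OCc3ccccc3)c2)c1 | intermediate
22 | IN1159, 2-(4-hydroxybenzyl)-3-[2-(3-hydroxyphenyl)ethyl]-5-methoxyphenol | COc1cc(O)c(Cc2ccc(O)cc2)c(CCc2cccc(O)c2)c1 | target

## Step count

Total step count: 11.
Longest linear sequence: 10 steps (steps 1-6 and 8-11, from 3-iodophenol). Step 7 is a one-step side branch.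

## Steps most likely to fail

**Step 8 (alpha-prime benzylation).**
- What may go wrong: proton exchange between enolate and product followed by a second alkylation, attack through oxygen, slow substitution next to the C5 chain, and decay of the labile bromide before it reacts.
- The fallback sets out from 13 and comes back at 21. It forms the same C6–CH2(ring C) bond from the same enolate.
- Enolate 16 is generated from 13 as in step 8. It is added at -78 °C to 4-(benzyloxy)benzaldehyde F1 (bought). This aldol addition cannot occur twice, and it should give beta-hydroxy ketone F2 as a diastereomer mixture.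
- MsCl and Et3N in CH2Cl2 at 0 °C convert F2 to mesylate F3. DBU eliminates F3 in the same flask (E1cB) to the (E)-6-benzylidene enone F4.
- F4 is a constitutional isomer of 21 with the missing unsaturation outside the ring. Catalytic RhCl3·3H2O in hot MeOH should move this double bond into the ring by rhodium hydride addition and beta-hydride elimination. This is the known exo-to-endo isomerization that turns arylidenecyclohexenones into benzylphenols. It gives 20 and from it 21.
- MeOH is chosen so that any acid-catalysed alkoxy exchange at C3 is degenerate. Steps 9 and 10 are then not needed.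

**Step 10 (Saegusa-Ito dehydrogenation).**
- What may go wrong: slow transfer of the fully substituted, crowded C6 from silicon to palladium, protodesilylation back to the ketone, and beta-hydride elimination toward the benzylic CH2 instead of C5.
- The fallback sets out from 17 and comes back at 21.
- Enolate 18 is regenerated with LiN(iPr)2 and quenched with PhSeCl at -78 °C to give alpha-phenylselanyl ketone F5. Selenium should enter opposite the C5 chain and therefore sit cis to C5–H.
- H2O2 and pyridine in CH2Cl2 at 0 °C give selenoxide F6. Its syn elimination at or below room temperature leads to 20 and on to 21.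
- Material that eliminates toward the benzylic CH2 appears as the benzylidene enone F4. F4 is not a simple keto-enol tautomer of the phenol, so it is taken to 21 with RhCl3·3H2O in MeOH as described for step 8.

**Step 9 (second enolization and silylation).**
- What may go wrong: incomplete removal of the hindered tertiary C6–H, and hydrolytic loss of the silyl group from the acid-sensitive diene during isolation.
- The fallback sets out from 13 and comes back at 21. It places the leaving group on C6 before the benzyl group, so that no hindered ketone has to be enolized and dialkylation is impossible.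
- Compound 13 is treated with LiN(iPr)2 (2 equiv) and PhSSPh to give 6-(phenylsulfanyl) enone F7.
- The more acidic C6–H of F7 is removed with NaH in THF/DMF and the enolate is alkylated with 15 to give the quaternary sulfide F8.
- mCPBA (1 equiv, CH2Cl2, -78 °C) gives sulfoxide F9.
- Because the benzyl group should enter opposite the C5 chain, sulfur ends up trans to C5–H. Thermal syn elimination (toluene, CaCO3, 80-110 °C) is therefore expected to run mainly toward the benzylic CH2 and give benzylidene enone F4. RhCl3·3H2O in MeOH isomerizes F4 to 21.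

## Further compounds

F1 | step 8 | 4-(benzyloxy)benzaldehyde (bought) | O=Cc1ccc(OCc2ccccc2)cc1
F2 | step 8 | 6-{[4-(benzyloxy)phenyl](hydroxy)methyl}-3-methoxy-5-[2-(3-(benzyloxy)phenyl)ethyl]cyclohex-2-en-1-one (beta-hydroxy ketone, racemic diastereomer mixture) | COC1=CC(=O)C(C(O)c2ccc(OCc3ccccc3)cc2)C(CCc2cccc(OCc3ccccc3)c2)C1
F3 | step 8 | methanesulfonate of F2 (mesylate, racemic diastereomer mixture, not isolated) | COC1=CC(=O)C(C(OS(C)(=O)=O)c2ccc(OCc3ccccc3)cc2)C(CCc2cccc(OCc3ccccc3)c2)C1
F4 | step 8 | racemic (E)-6-[4-(benzyloxy)benzylidene]-3-methoxy-5-[2-(3-(benzyloxy)phenyl)ethyl]cyclohex-2-en-1-one (benzylidene enone) | COC1=CC(=O)/C(=C/c2ccc(OCc3ccccc3)cc2)C(CCc2cccc(OCc3ccccc3)c2)C1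
F5 | step 10 | 6-[4-(benzyloxy)benzyl]-3-methoxy-5-[2-(3-(benzyloxy)phenyl)ethyl]-6-(phenylselanyl)cyclohex-2-en-1-one (alpha-phenylselanyl ketone, racemic) | COC1=CC(=O)C([Se]c2ccccc2)(Cc2ccc(OCc3ccccc3)cc2)C(CCc2cccc(OCc3ccccc3)c2)C1
F6 | step 10 | selenoxide of F5 (racemic, not isolated) | COC1=CC(=O)C([Se](=O)c2ccccc2)(Cc2ccc(OCc3ccccc3)cc2)C(CCc2cccc(OCc3ccccc3)c2)C1
F7 | step 9 | 3-methoxy-5-[2-(3-(benzyloxy)phenyl)ethyl]-6-(phenylsulfanyl)cyclohex-2-en-1-one (racemic diastereomer mixture) | COC1=CC(=O)C(Sc2ccccc2)C(CCc2cccc(OCc3ccccc3)c2)C1
F8 | step 9 | 6-[4-(benzyloxy)benzyl]-3-methoxy-5-[2-(3-(benzyloxy)phenyl)ethyl]-6-(phenylsulfanyl)cyclohex-2-en-1-one (quaternary sulfide, racemic) | COC1=CC(=O)C(Sc2ccccc2)(Cc2ccc(OCc3ccccc3)cc2)C(CCc2cccc(OCc3ccccc3)c2)C1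
F9 | step 9 | sulfoxide of F8 (racemic, mixture at sulfur) | COC1=CC(=O)C(S(=O)c2ccccc2)(Cc2ccc(OCc3ccccc3)cc2)C(CCc2cccc(OCc3ccccc3)c2)C1
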